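5.31 is the ratio of G to J that you carry through this flask: the plateau ratio, G summed over J in the delta run from 3.00 min on, as read with its scatter.

| flask | Z | X | remark | time |
|---|---|---|---|---|
| delta | 2 mM | 1.3 equiv | the very flask that is asked about, followed so far |  |
| theta | 4 mM | 1.3 equiv | run made earlier |  |
| flask | 2.0 mM | 1.30 equiv |  | 1.0 h |

| run | time / min | G / % | J / % | Q / % |
|---|---|---|---|---|
| delta | 1.33 | 56.0 | 9.8 | 0.9 |
| delta | 3.00 | 57.0 | 11.2 | 0 |
| delta | 8.00 | 57.1 | 9.9 | 0 |
| delta | 20.0 | 55.7 | 10.9 | 0 |
| theta | 5.00 | 67.6 | 10.9 | 0.3 |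
| theta | 12.0 | 68.9 | 12.4 | 0.7 |
| theta | 25.0 | 65.9 | 10.4 | 0 |
| theta | 60.0 | 67.5 | 12.5 | 0 |

(each reading ± 1 percentage point)

- at 1.0 h, what has stopped the reaction, if anything has (all of Z has reacted / it is still moving / X has run out first)
- G at 1.0 h, in percent of the Z charged
- J at 1.0 h, in percent of the Z charged
- amount of Q if the flask were left three thousand times as long, in percent of the Z charged

- in percentages every species weighs as the Z in it: one G counts as two
- steps under discussion: X + Q -> L; X -> E; Z + X -> Q; Z + Q -> G; Z + X -> J; X + J -> L
- the reaction counts as stopped when no species that holds the Z changes by six tenths of a point or more over the second half of the time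

Bracket G in the delta flask at 1.0 h. From above, the balance with J near 10.7% caps G at 89.3%; from below, no listed step consumes G, so it keeps about the 56.6% it has reached. You can tighten the top, because J goes from 11.2% to 10.9%, a shift smaller than the scatter, although X + J → L is among the steps, so I read the flask as stopped by X, not by Z, with Q staying at its 0%. Two standard errors then put G between 55.4% and 57.8%. Going round once more with the theta run, at twice the Z, the same ratio reads 5.73, close enough for me to try it on other flasks.

The forecast, X has run out first with G 56.5%, J 10.5% and Q 0% in the long run, puts its G inside my bracket  and says “The stop is X running out, not Z.”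

The flask gives this: X has run out first, G 56.8%, J 10.6%, Q 0% in the long run, with X at 0% and Z at 27%, and a ratio of 5.36 beside your 5.31.

    X + Q → L (k = 25.0 M⁻¹ s⁻¹)
    X → E (k = 0.110 s⁻¹)
    Z + X → Q (k = 33.0 M⁻¹ s⁻¹)
    Z + Q → G (k = 96.0 M⁻¹ s⁻¹)
    Z + X → J (k = 13.0 M⁻¹ s⁻¹)
    X + J → L (k = 21.0 M⁻¹ s⁻¹)

In this flask X goes to E at 0.110 s⁻¹, faster than the 0.0920 s⁻¹ at which it meets Z as charged. At 1.00 h E stands at 1.60 mM, with X at 0% of its charge of 1.30 equiv. On the neighbour flask with 0.520 equiv of X, all else held, your ratio of 5.31 gives G 30.0% from that flask's J of 5.65%, and the computed G there is 29.3%.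

All runs were computed with constants of no real substance, noise included.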